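**Retrosynthetic overview**
1. Target ⇒ the 3-methyl-2,5-dihydro-1-benzoxepine stearate. The last unsaturation (C5–H plus a CH3 hydrogen) is put in at the end, as a desaturase would do.
2. Dihydrobenzoxepine ⇒ the isomeric 2,2-dimethyl-2H-chromene stearate. A light-driven ring expansion (retro-oxa-6π, [1,7]-H shift, O–CH2 closure) moves the aryl–O bond from prenyl C3 to a prenyl methyl carbon.
3. Chromene stearate ⇒ 2,2-dimethylchromene-6-carbaldehyde + stearoyl chloride, joined by a one-pot reductive acylation.
4. Chromene aldehyde ⇒ 4-hydroxybenzaldehyde + prenal diethyl acetal, through an o-quinone methide and oxa-6π closure.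
5. Ring order: the arene is bought, the pyran ring is made first, and the oxepine ring is made second by expanding the pyran.

Assumption: the target has no stereocentre and no stereogenic double bond (the ring C4=C5 alkene is cis by ring constraint), so it is achiral and needs no enantiocontrol; its biosynthesis is taken as p-hydroxybenzoate-derived C7 unit → ortho-C-prenylation → o-quinone methide/2,2-dimethylchromene → shift of the aryl–O bond to a prenyl methyl carbon → desaturation → acylation with stearate (C18).

**Step 1**
Reactants: 1 4-hydroxybenzaldehyde; 2 1,1-diethoxy-3-methylbut-2-ene (prenal diethyl acetal)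
Product: 4 2,2-dimethyl-2H-chromene-6-carbaldehyde, via o-quinone methide 3 (not isolated)
Conditions: 2 (1.5 equiv), 3-picoline (0.25 equiv), p-xylene, 140 °C, EtOH distilled off, 24 h
Reagents that add atoms: 1,1-diethoxy-3-methylbut-2-ene, CCOC(OCC)C=C(C)C
Why: This is the thermal, picoline-buffered chromenylation of an acidic phenol with an enal acetal, in which acetal exchange, ortho C–C bond formation and loss of two EtOH give the (Z)-o-quinone methide 3, which closes by oxa-6π electrocyclisation, the closure assumed for prenylphenol-derived chromenes in nature; no stereocentre is formed.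

**Step 2**
Reactants: 4 2,2-dimethyl-2H-chromene-6-carbaldehyde; 5 octadecanoyl chloride (stearoyl chloride)
Product: 7 (2,2-dimethyl-2H-chromen-6-yl)methyl octadecanoate, via aluminium alkoxide 6 (not isolated)
Conditions: DIBAL-H (1.05 equiv), CH2Cl2, −78 °C, 30 min; then pyridine (3 equiv), DMAP (0.2 equiv), 5 (1.3 equiv), −78 °C → rt; aq. Rochelle salt
Reagents that add atoms: octadecanoyl chloride, ClC(=O)CCCCCCCCCCCCCCCCC
Why: This is a one-pot reductive acylation in which DIBAL-H adds hydride 1,2 to the aldehyde and the diisobutylaluminium alkoxide 6 is acylated in situ under pyridine/DMAP catalysis (the trapping used in the reductive acetylation of esters), with the chromene alkene and aryl ether inert to both reagents; no stereocentre is formed.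

**Step 3**
Reactants: 7 (2,2-dimethyl-2H-chromen-6-yl)methyl octadecanoate
Product: 10 (3-methyl-2,5-dihydro-1-benzoxepin-7-yl)methyl octadecanoate, via o-quinone methide 8 (not isolated), via Z-dienylphenol 9 (not isolated)
Conditions: hν (medium-pressure Hg lamp, Pyrex filter, λ > 300 nm), degassed cyclohexane (5 mM), FEP flow coil, 30–35 °C, ca. 1 h residence
Reagents that add atoms: none
Why: Proposed new method: light opens the pyran by retro-oxa-6π electrocyclisation to the (Z)-o-quinone methide 8, a thermal antarafacial [1,7]-H shift from a prenyl methyl group to oxygen gives the (Z)-dienylphenol 9, and a second photon drives intramolecular O–H transfer to the styrenyl carbon (future C5) with collapse of the phenoxyl/allyl pair at the terminal CH2 (net 7-endo 1,4-hydroaryloxylation of the diene), so that 10, whose unconjugated anisole-type chromophore is transparent above 300 nm, builds up as the only photostable isomer; the closest known reaction types are the photochromic ring opening/[1,7]-H shift of 2,2-dimethylchromenes and their photochemical ring expansion to 2,5-dihydro-1-benzoxepines in resorcinol-derived cases, and no stereocentre is formed.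

**Step 4**
Reactants: 10 (3-methyl-2,5-dihydro-1-benzoxepin-7-yl)methyl octadecanoate
Product: 12 (3-methylidene-2,3-dihydro-1-benzoxepin-7-yl)methyl octadecanoate (target), via allyl cation 11 (not isolated)
Conditions: DDQ (1.1 equiv), 2,6-dichloropyridine (2 equiv), 4 Å MS, ClCH2CH2Cl, 0 °C → rt
Reagents that add atoms: none
Why: This is a DDQ dehydrogenation (hydride abstraction then proton loss, the reaction type that turns aryl-prenyl groups into aryl-3-methylbuta-1,3-dienyl groups), in which the C5–H bond is benzylic, allylic and activated by the ortho ring oxygen, so hydride loss gives the delocalised cation 11, which should lose a proton from the freely rotating, better hyperconjugating CH3 rather than from the oxygen-deactivated C2–H to give the exocyclic diene, which is locked s-trans and cannot add DDQ in a Diels–Alder reaction, while the 4-alkoxybenzyl ester resists DDQ as PMB esters do; no stereocentre is formed.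

**Compound list**
1 | 4-hydroxybenzaldehyde | O=Cc1ccc(O)cc1 | starting material
2 | 1,1-diethoxy-3-methylbut-2-ene | CCOC(OCC)C=C(C)C | starting material
3 | (3Z)-3-(3-methylbut-2-en-1-ylidene)-4-oxocyclohexa-1,5-diene-1-carbaldehyde (o-quinone methide) | O=C1C=CC(C=O)=C/C1=C/C=C(C)C | intermediate
4 | 2,2-dimethyl-2H-chromene-6-carbaldehyde | CC1(C)C=Cc2cc(C=O)ccc2O1 | intermediate
5 | octadecanoyl chloride | ClC(=O)CCCCCCCCCCCCCCCCC | starting material
6 | diisobutylaluminium (2,2-dimethyl-2H-chromen-6-yl)methoxide | CC(C)C[Al](CC(C)C)OCc1ccc2OC(C)(C)C=Cc2c1 | intermediate
7 | (2,2-dimethyl-2H-chromen-6-yl)methyl octadecanoate | CC1(C)C=Cc2cc(COC(=O)CCCCCCCCCCCCCCCCC)ccc2O1 | intermediate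
8 | [(3Z)-3-(3-methylbut-2-en-1-ylidene)-4-oxocyclohexa-1,5-dien-1-yl]methyl octadecanoate (o-quinone methide) | O=C1C=CC(COC(=O)CCCCCCCCCCCCCCCCC)=C/C1=C/C=C(C)C | intermediate
9 | {4-hydroxy-3-[(1Z)-3-methylbuta-1,3-dien-1-yl]phenyl}methyl octadecanoate | C=C(C)/C=C\c1cc(COC(=O)CCCCCCCCCCCCCCCCC)ccc1O | intermediate
10 | (3-methyl-2,5-dihydro-1-benzoxepin-7-yl)methyl octadecanoate | CC1=CCc2cc(COC(=O)CCCCCCCCCCCCCCCCC)ccc2OC1 | intermediate
11 | 3-methyl-7-[(octadecanoyloxy)methyl]-2H-1-benzoxepinyl allyl cation (C3/C5 delocalised, ion pair with DDQH−) | C[C+]1C=Cc2cc(COC(=O)CCCCCCCCCCCCCCCCC)ccc2OC1 | intermediate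
12 | (3-methylidene-2,3-dihydro-1-benzoxepin-7-yl)methyl octadecanoate | C=C1C=Cc2cc(COC(=O)CCCCCCCCCCCCCCCCC)ccc2OC1 | target

**Total step count:** 4. **Longest linear sequence:** 4 (1 → 4 → 7 → 10 → 12).

**Steps most likely to fail, and fallbacks**

Step 3 is the most exposed.
- The first-photon chemistry (7 → 8 → 9) is well behaved.
- The second, ring-closing photochemical event may fail on a mono-oxygenated chromene.
- Compound 9 is a 4-hydroxybenzyl ester and may lose stearate by way of a p-quinone methide.

The fallback sets out from 7 and comes back at 12, bypassing 10. Irradiate only to partial conversion and separate the (Z)-dienylphenol 9 from recyclable 7 by cold chromatography. Then close the ring in the ground state with Pd(OAc)2 (10 mol %) and 1,4-benzoquinone (1.2 equiv) in THF at 0 °C → rt. Phenoxypalladation at the terminal diene carbon gives a ring π-allylpalladium species, and β-hydride loss from the methyl group delivers 12. This combines Bäckvall-type diene oxidation with Hosokawa-type oxidative phenol cyclisation. The competing 6-exo attack gives a neopentyl σ-palladium species with no β-hydrogen, which can only revert or protonate back to 7. This detour makes no new compound (F0).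

Step 4 is next.
- Cation 11 could lose the C2 proton and give the endocyclic 3-methyl-1-benzoxepine.
- Cation 11 could be captured by DDQH− or by traces of water.

The fallback sets out from 10 and comes back at 12. It replaces hydride abstraction with radical halogenation followed by base-controlled elimination. Wohl–Ziegler bromination (NBS, AIBN, PhCF3, 80 °C) attacks the weakest C–H bond (C5, which is both benzylic and allylic) and gives (5-bromo-3-methyl-2,5-dihydro-1-benzoxepin-7-yl)methyl octadecanoate F1. The crude bromide is treated with DBU in toluene at 0 °C → rt. The bulky base removes the exposed methyl proton in a 1,4-elimination (E2′).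

Step 1 is third.
- The condensation may be low-yielding with the formyl group present, through acetal scrambling and tar formation at 140 °C.

The fallback sets out from 1 and comes back at 4. It separates C–C bond formation from ring closure, as the biosynthesis does. Direct ortho-C-prenylation of 1 with prenyl bromide in aqueous KOH at rt gives 4-hydroxy-3-(3-methylbut-2-en-1-yl)benzaldehyde F2. The yield is modest, but the materials are cheap and the O-prenyl ether is easily removed. Dehydrogenation with DDQ in refluxing 1,4-dioxane then generates the same o-quinone methide 3, which electrocyclises to 4.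

**Further compounds**
F0 | step 3 | none | none
F1 | step 4 | (5-bromo-3-methyl-2,5-dihydro-1-benzoxepin-7-yl)methyl octadecanoate (racemic) | CC1=CC(Br)c2cc(COC(=O)CCCCCCCCCCCCCCCCC)ccc2OC1
F2 | step 1 | 4-hydroxy-3-(3-methylbut-2-en-1-yl)benzaldehyde | CC(C)=CCc1cc(C=O)ccc1O
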